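**Retrosynthetic overview**
1. The strategy rests on ring C, a 2-aryl-tetrahydropyran-4-one: O1–C2 is the carbonyl group of 3,4,5-trimethoxybenzaldehyde, C3–C4–C4a–C8a is an oxygenated four-carbon diene, and the C4a=C8a enone (a vinylogous ester) left by the cycloaddition is the handle for ring A.
2. Ring C is formed first (step 1): a catalytic enantioselective formal hetero-Diels–Alder reaction makes C2–C3 and O1–C8a and sets C2, the only stereocentre.
3. Ring A is formed second, disconnected at C8–C8a and C4a–C5: C5–C8 with the 7-OMe and the 6-prenyl group arrive as one vinylketene acetal made from methyl acetoacetate and prenyl bromide.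
4. C8–C8a is made by vinylogous Mukaiyama–Michael addition, C4a=C8a is restored by Saegusa–Ito oxidation, and C4a–C5 is closed by a Claisen condensation, so that aromatisation needs only tautomerisation and no elimination across the ring fusion.

Key step: step 1

Assumption: the catalyst from (S)-BINOL and Ti(OiPr)4 is taken to deliver the diene to the si face of the aryl aldehyde (2S product); should the sense prove opposite, (R)-BINOL is used and nothing else changes.

**Step 1**
Reactants: 1 3,4,5-trimethoxybenzaldehyde; 2 trans-1-methoxy-3-(trimethylsilyloxy)buta-1,3-diene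
Product: 4 (2S)-2-(3,4,5-trimethoxyphenyl)-2,3-dihydro-4H-pyran-4-one, via aldol silyl ether 3 (not isolated)
Conditions: (S)-BINOL (20 mol%), Ti(OiPr)4 (20 mol%), 4 Å MS, Et2O, −20 °C; then CF3CO2H (0.5 equiv), CH2Cl2, 0 °C
Reagents that add atoms: none
Why: The aldehyde bound to the chiral BINOL titanate (tetravalent titanium) is attacked at its carbonyl carbon (future C2) by the unsubstituted CH2 terminus of the silyloxy diene (future C3), and silyl transfer gives the Mukaiyama aldol silyl ether 3 and frees the catalyst. Trifluoroacetic acid then liberates the C2 hydroxyl, which adds to the β-methoxy enone in a 6-endo-trig oxa-Michael closure (O1–C8a), and loss of methanol restores the C4a=C8a enone, so ring C results as the formal [4+2] adduct. The closest known reaction type is the BINOL–titanium catalysed enantioselective formal hetero-Diels–Alder reaction of aromatic aldehydes with 1-methoxy-3-silyloxybutadienes. The only new stereocentre, C2, is set in the aldol event by catalyst control of the aldehyde face (si-face attack gives 2S) and is not involved in the ring closure. Regiochemistry follows from the polarity of the diene alone, and the aldehyde is unhindered and non-enolisable, so facial selectivity is the single selectivity required; the acid is kept substoichiometric and cold because the carbinol is benzylic to an electron-rich arene.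

**Step 2**
Reactants: 5 methyl acetoacetate; 6 prenyl bromide
Product: 7 methyl 2-acetyl-5-methylhex-4-enoate (racemic)
Conditions: NaH (1.0 equiv), THF, 0 °C; then 6 (0.95 equiv), 0 °C → rt
Reagents that add atoms: none
Why: Acetoacetic ester alkylation, an SN2 C-alkylation of the stabilised enolate by a primary allylic bromide, with the bromide as limiting reagent to suppress dialkylation.

**Step 3**
Reactants: 7 methyl 2-acetyl-5-methylhex-4-enoate
Product: 9 methyl 3-methoxy-2-(3-methylbut-2-en-1-yl)but-2-enoate (E/Z mixture), via dimethyl ketal 8 (not isolated)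
Conditions: HC(OMe)3 (neat, 5 equiv), TsOH·H2O (2 mol%), rt; NaOMe quench; distil under reduced pressure
Reagents that add atoms: trimethyl orthoformate, COC(OC)OC
Why: Acid-catalysed ketalisation with the orthoformate followed by loss of methanol from 8 is the standard enol ether synthesis for 3-methoxy-2-enoates; catalytic acid in an anhydrous medium at room temperature should spare the prenyl olefin, and all enol ether isomers converge on one dienolate in step 4.

**Step 4**
Reactants: 9 methyl 3-methoxy-2-(3-methylbut-2-en-1-yl)but-2-enoate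
Product: 10 tert-butyl{[1,3-dimethoxy-2-(3-methylbut-2-en-1-yl)buta-1,3-dien-1-yl]oxy}dimethylsilane
Conditions: LDA (1.1 equiv), THF, −78 °C; TBSCl (1.2 equiv), DMPU, −78 → 0 °C
Reagents that add atoms: tert-butyldimethylsilyl chloride, CC(C)(C)[Si](C)(C)Cl
Why: γ-Deprotonation of the 3-methoxy enoate to the lithium dienolate and O-silylation is the usual vinylketene acetal synthesis; the tert-butyldimethylsilyl group is chosen so that step 5 delivers an isolable silyl enol ether.

**Step 5**
Reactants: 4 (2S)-2-(3,4,5-trimethoxyphenyl)-2,3-dihydro-4H-pyran-4-one; 10 the silyl vinylketene acetal (1.5 equiv)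
Product: 11 methyl 4-[(2S,6R)-4-(tert-butyldimethylsilyloxy)-2-(3,4,5-trimethoxyphenyl)-3,6-dihydro-2H-pyran-6-yl]-3-methoxy-2-(3-methylbut-2-en-1-yl)but-2-enoate (2,6-trans, enoate E/Z mixture)
Conditions: TBSOTf (0.2 equiv), CH2Cl2, −78 °C; Et3N quench
Reagents that add atoms: none
Why: Vinylogous Mukaiyama–Michael addition in which the silyl triflate turns the vinylogous ester into a 4-silyloxy oxocarbenium ion that the unsubstituted diene terminus (C8) attacks at C8a, silyl transfer regenerating the catalyst and leaving a regiodefined C4=C4a silyl enol ether; axial attack anti to the C2 aryl group should give the 2,6-trans isomer, the new C8a centre being removed in step 6 and C2 staying untouched.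

**Step 6**
Reactants: 11 the trans silyl enol ether
Product: 12 methyl 3-methoxy-2-(3-methylbut-2-en-1-yl)-4-[(2S)-4-oxo-2-(3,4,5-trimethoxyphenyl)-3,4-dihydro-2H-pyran-6-yl]but-2-enoate
Conditions: Pd(OAc)2 (1.1 equiv), MeCN, rt
Reagents that add atoms: none
Why: Saegusa–Ito oxidation, in which divalent palladium forms the C4a palladium enolate and β-hydride elimination can only take the hydrogen at C8a, so C4a=C8a is restored regiospecifically with C8 now attached and zerovalent palladium is released.

**Step 7**
Reactants: 12 the 6-substituted dihydropyranone ester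
Product: 14 artoflavanone, (2S)-5-hydroxy-7-methoxy-6-(3-methylbut-2-en-1-yl)-2-(3,4,5-trimethoxyphenyl)-2,3-dihydro-4H-chromen-4-one, via dienone tautomer 13 (not isolated)
Conditions: LiHMDS (1.2 equiv), THF, −78 → 0 °C; then AcOH
Reagents that add atoms: none
Why: Intramolecular Claisen condensation in the acylphloroglucinol mode of polyketide cyclisation, in which deprotonation at C8 (flanked by both vinylogous carbonyl systems) gives an extended enolate whose C4a carbon attacks the ester carbonyl C5, methoxide leaves and dienone 13 tautomerises to the chelated 5-phenol; no stereocentre is formed, and about one equivalent of base at or below 0 °C should leave C3 un-enolised and C2 intact.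

**Compound list**
1 | 3,4,5-trimethoxybenzaldehyde | COc1cc(C=O)cc(OC)c1OC | starting material
2 | trans-1-methoxy-3-(trimethylsilyloxy)buta-1,3-diene | CO/C=C/C(=C)O[Si](C)(C)C | starting material
3 | (1E,5S)-1-methoxy-5-(3,4,5-trimethoxyphenyl)-5-(trimethylsilyloxy)pent-1-en-3-one | CO/C=C/C(=O)C[C@H](O[Si](C)(C)C)c1cc(OC)c(OC)c(OC)c1 | intermediate
4 | (2S)-2-(3,4,5-trimethoxyphenyl)-2,3-dihydro-4H-pyran-4-one | O=C1C[C@@H](c2cc(OC)c(OC)c(OC)c2)OC=C1 | intermediate
5 | methyl acetoacetate | CC(=O)CC(=O)OC | starting material
6 | prenyl bromide (1-bromo-3-methylbut-2-ene) | CC(C)=CCBr | starting material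
7 | methyl 2-acetyl-5-methylhex-4-enoate (racemic) | CC(=O)C(CC=C(C)C)C(=O)OC | intermediate
8 | methyl 2-(1,1-dimethoxyethyl)-5-methylhex-4-enoate | COC(=O)C(CC=C(C)C)C(C)(OC)OC | intermediate
9 | methyl 3-methoxy-2-(3-methylbut-2-en-1-yl)but-2-enoate (E/Z mixture) | COC(C)=C(CC=C(C)C)C(=O)OC | intermediate
10 | tert-butyl{[1,3-dimethoxy-2-(3-methylbut-2-en-1-yl)buta-1,3-dien-1-yl]oxy}dimethylsilane | C=C(OC)C(CC=C(C)C)=C(OC)O[Si](C)(C)C(C)(C)C | intermediate
11 | methyl 4-[(2S,6R)-4-(tert-butyldimethylsilyloxy)-2-(3,4,5-trimethoxyphenyl)-3,6-dihydro-2H-pyran-6-yl]-3-methoxy-2-(3-methylbut-2-en-1-yl)but-2-enoate (2,6-trans) | COC(=O)C(CC=C(C)C)=C(OC)C[C@@H]1C=C(O[Si](C)(C)C(C)(C)C)C[C@@H](c2cc(OC)c(OC)c(OC)c2)O1 | intermediate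
12 | methyl 3-methoxy-2-(3-methylbut-2-en-1-yl)-4-[(2S)-4-oxo-2-(3,4,5-trimethoxyphenyl)-3,4-dihydro-2H-pyran-6-yl]but-2-enoate | COC(=O)C(CC=C(C)C)=C(OC)CC1=CC(=O)C[C@@H](c2cc(OC)c(OC)c(OC)c2)O1 | intermediate
13 | (2S)-7-methoxy-6-(3-methylbut-2-en-1-yl)-2-(3,4,5-trimethoxyphenyl)-2,3-dihydro-4H-chromene-4,5(4aH)-dione (keto tautomer of ring A) | COC1=C(CC=C(C)C)C(=O)C2C(=O)C[C@@H](c3cc(OC)c(OC)c(OC)c3)OC2=C1 | intermediate
14 | artoflavanone, (2S)-5-hydroxy-7-methoxy-6-(3-methylbut-2-en-1-yl)-2-(3,4,5-trimethoxyphenyl)-2,3-dihydro-4H-chromen-4-one | COc1cc2c(c(O)c1CC=C(C)C)C(=O)C[C@@H](c1cc(OC)c(OC)c(OC)c1)O2 | target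

**Step count**
Total: 7 steps. Longest linear sequence: 6 steps (5 and 6 → 7 → 9 → 10 → 11 → 12 → 14, steps 2 to 7).

**Steps most likely to fail**

1. Step 7, closure of ring A. In the delocalised anion the ester carbonyl is itself part of the enolate system, so acylation at C4a may be slow. The base would then have time to enolise C3 and open ring C by retro-oxa-Michael elimination, which erodes the configuration at C2. The fallback sets out from 12 and closes the ring through a ketene under near-neutral conditions. Me3SnOH (1,2-dichloroethane, 80 °C) would cleave the methyl ester to the carboxylic acid F1. 1-Chloro-N,N,2-trimethylprop-1-en-1-amine (CH2Cl2, 0 °C) would convert it into the acid chloride F2 without free acid. Et3N would then remove a C8 proton and chloride to give the dienylketene F3, whose 6π-electrocyclisation (the closing event of vinylketene-based benzannulations) forms C4a–C5. This returns to the route at dienone 13, which tautomerises to 14.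

2. Step 5, vinylogous Mukaiyama–Michael addition. The silyl triflate may ionise the benzylic C2–O1 bond of the electron-rich 2-aryl oxocarbenium ion and so erode the ee. The cationic ester terminus may also be trapped by the new silyl enol ether, closing C4a–C5 too early and at the wrong oxidation level, or the ketene acetal may be desilylated before it adds. The fallback sets out from 4 and replaces the ionic addition and the palladium oxidation by a cycloaddition on a halogenated enone; it is the less certain line, because the final loss of HBr has to occur across the ring fusion. Br2 (CH2Cl2, −78 °C) followed by Et3N would give the 5-bromo enone F4 by addition and dehydrobromination. Heating F4 with diene 10 (toluene, 80–100 °C) would give cycloadduct F5, the halogen activating the dienophile as in 2-halocycloalkenones and the diene polarity again placing C8 on C8a. Dilute acid would collapse the silyl methyl ketal to the bromo enedione F6. Dehydrobromination (DBU, or LiBr and Li2CO3 in DMF) would give the cross-conjugated dienone F7, which tautomerises and returns to the route at 14.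

3. Step 1, the key step. The electron-rich aldehyde is a weak electrophile, so the catalysed aldol addition may be slow enough for a non-selective silyl-cation pathway to compete, giving insufficient facial selectivity. Acid-induced ionisation at the benzylic carbinol during ring closure would have the same effect. The fallback sets out from 1 and uses a stoichiometric chiral boron enolate. (E)-4-Chlorobut-3-en-2-one would be enolised with Ipc2BCl (B-chlorodiisopinocampheylborane, the antipode that attacks the si face) and iPr2NEt in Et2O at −78 °C and added to 1, with oxidative work-up, to give the chloro aldol F8. TMSOTf and iPr2NEt (CH2Cl2, −78 °C) would then induce 6-endo oxa-Michael addition and loss of chloride, closing ring C and returning to the route at 4.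

**Further compounds**
F1 | step 7 | 3-methoxy-2-(3-methylbut-2-en-1-yl)-4-[(2S)-4-oxo-2-(3,4,5-trimethoxyphenyl)-3,4-dihydro-2H-pyran-6-yl]but-2-enoic acid | OC(=O)C(CC=C(C)C)=C(OC)CC1=CC(=O)C[C@@H](c2cc(OC)c(OC)c(OC)c2)O1
F2 | step 7 | 3-methoxy-2-(3-methylbut-2-en-1-yl)-4-[(2S)-4-oxo-2-(3,4,5-trimethoxyphenyl)-3,4-dihydro-2H-pyran-6-yl]but-2-enoyl chloride | ClC(=O)C(CC=C(C)C)=C(OC)CC1=CC(=O)C[C@@H](c2cc(OC)c(OC)c(OC)c2)O1
F3 | step 7 | 3-methoxy-2-(3-methylbut-2-en-1-yl)-4-[(2S)-4-oxo-2-(3,4,5-trimethoxyphenyl)-3,4-dihydro-2H-pyran-6-yl]buta-1,3-dien-1-one (dienylketene) | O=C=C(CC=C(C)C)C(OC)=CC1=CC(=O)C[C@@H](c2cc(OC)c(OC)c(OC)c2)O1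
F4 | step 5 | (2S)-5-bromo-2-(3,4,5-trimethoxyphenyl)-2,3-dihydro-4H-pyran-4-one | O=C1C[C@@H](c2cc(OC)c(OC)c(OC)c2)OC=C1Br
F5 | step 5 | (2S)-4a-bromo-5-(tert-butyldimethylsilyloxy)-5,7-dimethoxy-6-(3-methylbut-2-en-1-yl)-2-(3,4,5-trimethoxyphenyl)-2,3,4a,5,8,8a-hexahydro-4H-chromen-4-one | COC1=C(CC=C(C)C)C(OC)(O[Si](C)(C)C(C)(C)C)C2(Br)C(=O)C[C@@H](c3cc(OC)c(OC)c(OC)c3)OC2C1
F6 | step 5 | (2S)-4a-bromo-7-methoxy-6-(3-methylbut-2-en-1-yl)-2-(3,4,5-trimethoxyphenyl)-2,3,8,8a-tetrahydro-4H-chromene-4,5(4aH)-dione | COC1=C(CC=C(C)C)C(=O)C2(Br)C(=O)C[C@@H](c3cc(OC)c(OC)c(OC)c3)OC2C1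
F7 | step 5 | (2S)-7-methoxy-6-(3-methylbut-2-en-1-yl)-2-(3,4,5-trimethoxyphenyl)-2,3-dihydro-4H-chromene-4,5(8H)-dione | COC1=C(CC=C(C)C)C(=O)C2=C(C1)O[C@H](c1cc(OC)c(OC)c(OC)c1)CC2=O
F8 | step 1 | (1E,5S)-1-chloro-5-hydroxy-5-(3,4,5-trimethoxyphenyl)pent-1-en-3-one | Cl/C=C/C(=O)C[C@H](O)c1cc(OC)c(OC)c(OC)c1
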